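**Retrosynthetic overview**

1. The nitrogen heterocycle is closed last, by Bischler–Napieralski cyclisation (C1–C8a) of an N-acetyl (S)-1-arylpropan-2-amine on the finished biaryl. C3 (S) is bought as N-Boc-L-alaninol and joined to the aryl ring by Grignard opening of its cyclic sulfamidate.
2. The strategy rests on the hydroxyl-bearing naphthalene ring (C5', C6', C7', C8', C8a', C4a'). Its C7'H=C8'H unit lies opposite the C5'–OH carbon and the aryl-bearing C6', so this ring is the aromatic tautomer of a cyclic ketone whose C7'=C8' bond can be made by ring-closing metathesis of a styrenyl dienol, followed by oxidation and tautomerisation.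
3. The dienol is cut at C5'–C6' into 2-ethenyl-6-methoxy-4-methylbenzaldehyde and a 1-arylallyl alcohol, joined by Pd/Et2Zn umpolung allylation to the branched adduct. The crowded C7–C6' biaryl bond is thus never made by cross-coupling; it starts as an aryl–C(sp3) bond grown from a formyl group placed between two methoxy groups by directed lithiation.
4. Ring order: two purchased benzene rings, then the naphthol carbocycle (closed in step 12, aromatised in step 13), then the dihydroisoquinoline ring (step 16).

Key step: step 12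

Assumption: the target is drawn without an axial descriptor, so the C7–C6' biaryl axis is treated as stereochemically undefined and C3 (S) is the only stereocentre to be controlled.

**Route**

Step 1
Reactants: 1 tert-butyl N-[(2S)-1-hydroxypropan-2-yl]carbamate (N-Boc-L-alaninol)
Product: 3 tert-butyl (4S)-4-methyl-1,2,3-oxathiazolidine-3-carboxylate 2,2-dioxide, via cyclic sulfamidite 2 (not isolated)
Conditions: SOCl2, pyridine, MeCN, −40 °C → rt; then RuCl3·xH2O (cat.), NaIO4, MeCN/H2O, 0 °C
Reagents that add atoms: thionyl chloride, O=S(Cl)Cl; sodium periodate, [Na+].[O-]I(=O)(=O)=O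
Why: Cyclisation of an N-Boc 1,2-amino alcohol with thionyl chloride and RuCl3/NaIO4 oxidation of the sulfamidite is the standard cyclic sulfamidate synthesis; it gives an O-electrophile that cannot rearrange through an aziridinium ion, and the C4 centre is not touched.

Step 2
Reactants: 4 1-bromo-3,5-dimethoxybenzene; 3 tert-butyl (4S)-4-methyl-1,2,3-oxathiazolidine-3-carboxylate 2,2-dioxide
Product: 7 tert-butyl N-[(2S)-1-(3,5-dimethoxyphenyl)propan-2-yl]carbamate, via 3,5-dimethoxyphenylmagnesium bromide 5 (not isolated), via N-sulfonate magnesium salt 6 (not isolated)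
Conditions: Mg, THF, reflux; then CuI (10 mol %), 3, THF, −20 → 0 °C; then 10% aq. citric acid, rt
Reagents that add atoms: none
Why: Copper-catalysed SN2 opening of a cyclic sulfamidate by an aryl Grignard reagent occurs only at the oxygen-bearing CH2, so the S centre is carried over unchanged, and mild acid then hydrolyses the N-sulfonate while leaving the Boc group.

Step 3
Reactants: 7 tert-butyl N-[(2S)-1-(3,5-dimethoxyphenyl)propan-2-yl]carbamate
Product: 8 (2S)-1-(3,5-dimethoxyphenyl)propan-2-amine
Conditions: TFA, CH2Cl2, rt; aq. NaOH work-up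
Reagents that add atoms: none
Why: Acidolysis of the tert-butyl carbamate should give the free primary amine without affecting the aryl methyl ethers or the stereocentre.

Step 4
Reactants: 8 (2S)-1-(3,5-dimethoxyphenyl)propan-2-amine
Product: 9 (2S)-N,N-dibenzyl-1-(3,5-dimethoxyphenyl)propan-2-amine
Conditions: BnBr (2.3 equiv), K2CO3, MeCN, 70 °C
Reagents that add atoms: benzyl bromide, BrCc1ccccc1
Why: Double N-alkylation gives a hindered tertiary amine with no acidic N–H that should tolerate organolithium, Grignard, organozinc, ruthenium carbene and periodinane reagents and is removable later by hydrogenolysis.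

Step 5
Reactants: 9 (2S)-N,N-dibenzyl-1-(3,5-dimethoxyphenyl)propan-2-amine
Product: 11 4-[(2S)-2-(dibenzylamino)propyl]-2,6-dimethoxybenzaldehyde, via 2,6-dimethoxyaryl lithium 10 (not isolated)
Conditions: n-BuLi, TMEDA, THF, 0 °C → rt; DMF, 0 °C; H2O
Reagents that add atoms: N,N-dimethylformamide, CN(C)C=O
Why: Directed ortho-metalation removes the ring proton flanked by both methoxy groups far faster than any benzylic or N-benzyl proton, and DMF formylates the aryllithium at that position.

Step 6
Reactants: 11 4-[(2S)-2-(dibenzylamino)propyl]-2,6-dimethoxybenzaldehyde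
Product: 12 1-{4-[(2S)-2-(dibenzylamino)propyl]-2,6-dimethoxyphenyl}prop-2-en-1-ol (both carbinol epimers)
Conditions: vinylmagnesium bromide, THF, −20 → 0 °C; aq. NH4Cl; Et3N-deactivated silica
Reagents that add atoms: vinylmagnesium bromide, C=C[Mg]Br
Why: Grignard 1,2-addition to the aryl aldehyde gives the allylic alcohol; the new carbinol centre is left uncontrolled because it becomes a planar π-allyl carbon in step 11.

Step 7
Reactants: 13 3,5-dimethoxytoluene
Product: 15 2,6-dimethoxy-4-methylbenzaldehyde, via 2,6-dimethoxy-4-methylphenyllithium 14 (not isolated)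
Conditions: n-BuLi, TMEDA, THF, 0 °C → rt; DMF, 0 °C; H2O
Reagents that add atoms: N,N-dimethylformamide, CN(C)C=O
Why: Directed ortho-metalation between the two methoxy groups and DMF quench is the established formylation of resorcinol dimethyl ethers at the doubly flanked position.

Step 8
Reactants: 15 2,6-dimethoxy-4-methylbenzaldehyde
Product: 16 2-hydroxy-6-methoxy-4-methylbenzaldehyde
Conditions: BCl3 (1.1 equiv), CH2Cl2, −78 → 0 °C; H2O
Reagents that add atoms: none
Why: Chelation-directed ether cleavage by BCl3 removes one methyl group ortho to the formyl group and should stop there, because the resulting aryloxyboron chelate deactivates the second methoxy group.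

Step 9
Reactants: 16 2-hydroxy-6-methoxy-4-methylbenzaldehyde
Product: 17 2-formyl-3-methoxy-5-methylphenyl trifluoromethanesulfonate
Conditions: Tf2O, pyridine, CH2Cl2, 0 °C
Reagents that add atoms: trifluoromethanesulfonic anhydride, O=S(=O)(OS(=O)(=O)C(F)(F)F)C(F)(F)F
Why: O-Sulfonylation of the phenol turns the former methoxy position into a cross-coupling handle activated by the ortho formyl group.

Step 10
Reactants: 17 2-formyl-3-methoxy-5-methylphenyl trifluoromethanesulfonate
Product: 18 2-ethenyl-6-methoxy-4-methylbenzaldehyde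
Conditions: vinylboronic acid pinacol ester, PdCl2(dppf) (5 mol %), K2CO3, dioxane/H2O, 80 °C
Reagents that add atoms: vinylboronic acid pinacol ester, C=CB1OC(C)(C)C(C)(C)O1
Why: Suzuki–Miyaura coupling of an electron-poor aryl triflate with a vinylboronate is reliable and leaves the aldehyde untouched.

Step 11
Reactants: 12 1-{4-[(2S)-2-(dibenzylamino)propyl]-2,6-dimethoxyphenyl}prop-2-en-1-ol; 18 2-ethenyl-6-methoxy-4-methylbenzaldehyde
Product: 20 2-{4-[(2S)-2-(dibenzylamino)propyl]-2,6-dimethoxyphenyl}-1-(2-ethenyl-6-methoxy-4-methylphenyl)but-3-en-1-ol (diastereomer mixture at C1/C2), via arylallyl ethylzinc 19 (not isolated)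
Conditions: Pd(PPh3)4 (10 mol %), Et2Zn (hexane solution, 3–4 equiv), THF, 0 °C → rt; aq. NH4Cl
Reagents that add atoms: none
Why: In this Tamaru-type umpolung allylation, zerovalent palladium ionises the zinc alkoxide of 12 to a π-allyl complex, and transmetalation with Et2Zn gives allylzinc 19 with zinc on the unsubstituted terminus; 19 should add to aldehyde 18 through a six-membered chair transition state at the aryl-bearing γ-carbon to give the branched homoallylic alcohol, and the two new sp3 centres (anti expected to prevail) are not controlled because both are erased in step 13.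

Step 12
Reactants: 20 2-{4-[(2S)-2-(dibenzylamino)propyl]-2,6-dimethoxyphenyl}-1-(2-ethenyl-6-methoxy-4-methylphenyl)but-3-en-1-ol
Product: 21 2-{4-[(2S)-2-(dibenzylamino)propyl]-2,6-dimethoxyphenyl}-8-methoxy-6-methyl-1,2-dihydronaphthalen-1-ol (diastereomer mixture at C1/C2)
Conditions: second-generation Grubbs catalyst (5 mol %), CH2Cl2 (0.01 M), 40 °C
Reagents that add atoms: none
Why: The ruthenium alkylidene should load first on the monosubstituted, non-conjugated allylic vinyl group of 20, add across the ortho-substituted styrene by intramolecular [2+2] cycloaddition and release the ring by cycloreversion, with loss of ethene driving the equilibrium. The closest known reaction type is ring-closing metathesis of 1-(2-vinylaryl)but-3-en-1-ols to 1,2-dihydronaphthalen-1-ols with the second-generation Grubbs catalyst. The six-membered carbocycle is closed by joining the two terminal alkene carbons of a 1,7-diene held on adjacent positions of the arene, the new C7'=C8' bond being endocyclic, and no other ring size is accessible from this diene. No stereocentre is created: the C5'/C6' centres enter as a mixture and are destroyed in step 13, and C3 (S) in the side chain is remote and untouched. The step needs cyclisation to outrun intermolecular metathesis and the benzylic carbinol to survive without losing water; high dilution and the rigid ortho tether should secure the first, and neutral, acid-free conditions at 40 °C the second. The hindered tertiary dibenzylamine is not expected to bind ruthenium.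

Step 13
Reactants: 21 2-{4-[(2S)-2-(dibenzylamino)propyl]-2,6-dimethoxyphenyl}-8-methoxy-6-methyl-1,2-dihydronaphthalen-1-ol
Product: 23 2-{4-[(2S)-2-(dibenzylamino)propyl]-2,6-dimethoxyphenyl}-8-methoxy-6-methylnaphthalen-1-ol, via 2H-naphthalen-1-one tautomer 22 (not isolated)
Conditions: Dess–Martin periodinane (1.2 equiv), NaHCO3, CH2Cl2, 0 °C → rt
Reagents that add atoms: none
Why: Dess–Martin oxidation of the benzylic alcohol gives ketone 22, whose α-hydrogen at the aryl-bearing carbon is allylic and benzylic, so enolisation to the aromatic 1-naphthol should be spontaneous and removes both uncontrolled sp3 centres.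

Step 14
Reactants: 23 2-{4-[(2S)-2-(dibenzylamino)propyl]-2,6-dimethoxyphenyl}-8-methoxy-6-methylnaphthalen-1-ol
Product: 24 2-{4-[(2S)-2-aminopropyl]-2,6-dimethoxyphenyl}-8-methoxy-6-methylnaphthalen-1-ol
Conditions: H2 (1–3 atm), Pd(OH)2/C, MeOH/EtOAc, rt
Reagents that add atoms: none
Why: Hydrogenolysis of both N-benzyl groups over Pd(OH)2/C should free the primary amine; no alkene remains, and the naphthalene and aryl ethers are inert under these conditions.

Step 15
Reactants: 24 2-{4-[(2S)-2-aminopropyl]-2,6-dimethoxyphenyl}-8-methoxy-6-methylnaphthalen-1-ol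
Product: 25 2-{4-[(2S)-2-acetamidopropyl]-2,6-dimethoxyphenyl}-8-methoxy-6-methylnaphthalen-1-yl acetate
Conditions: Ac2O, pyridine, DMAP (cat.), CH2Cl2, rt
Reagents that add atoms: acetic anhydride, CC(=O)OC(C)=O
Why: DMAP-catalysed acylation installs the acetamide that supplies C1 and its methyl group and masks the naphthol as an acetate so that it cannot be phosphorylated in step 16.

Step 16
Reactants: 25 2-{4-[(2S)-2-acetamidopropyl]-2,6-dimethoxyphenyl}-8-methoxy-6-methylnaphthalen-1-yl acetate
Product: 26 2-[(3S)-6,8-dimethoxy-1,3-dimethyl-3,4-dihydroisoquinolin-7-yl]-8-methoxy-6-methylnaphthalen-1-yl acetate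
Conditions: POCl3, MeCN, 80 °C; aq. NaHCO3 work-up
Reagents that add atoms: none
Why: In this Bischler–Napieralski cyclisation the activated amide attacks the ring position ortho to the side chain, which is ortho to one methoxy group and para to the other; the two such positions are constitutionally equivalent, so one dihydroisoquinoline results, and C3 is not involved.

Step 17
Reactants: 26 2-[(3S)-6,8-dimethoxy-1,3-dimethyl-3,4-dihydroisoquinolin-7-yl]-8-methoxy-6-methylnaphthalen-1-yl acetate
Product: 27 2-[(3S)-6,8-dimethoxy-1,3-dimethyl-3,4-dihydroisoquinolin-7-yl]-8-methoxy-6-methylnaphthalen-1-ol (target)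
Conditions: K2CO3 (cat.), MeOH, rt
Reagents that add atoms: none
Why: Base-catalysed transesterification of the aryl acetate with methanol should release the naphthol without touching the cyclic imine or the C3 stereocentre.

**Compound list**

1 | tert-butyl N-[(2S)-1-hydroxypropan-2-yl]carbamate (N-Boc-L-alaninol) | C[C@H](NC(=O)OC(C)(C)C)CO | starting material
2 | tert-butyl (4S)-4-methyl-1,2,3-oxathiazolidine-3-carboxylate 2-oxide (both S-oxide epimers) | C[C@H]1COS(=O)N1C(=O)OC(C)(C)C | intermediate
3 | tert-butyl (4S)-4-methyl-1,2,3-oxathiazolidine-3-carboxylate 2,2-dioxide | C[C@H]1COS(=O)(=O)N1C(=O)OC(C)(C)C | intermediate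
4 | 1-bromo-3,5-dimethoxybenzene | COc1cc(Br)cc(OC)c1 | starting material
5 | 3,5-dimethoxyphenylmagnesium bromide | COc1cc([Mg]Br)cc(OC)c1 | intermediate
6 | bromomagnesium N-(tert-butoxycarbonyl)-N-[(2S)-1-(3,5-dimethoxyphenyl)propan-2-yl]sulfamate | COc1cc(C[C@H](C)N(C(=O)OC(C)(C)C)S(=O)(=O)[O-])cc(OC)c1.[Mg+2].[Br-] | intermediate
7 | tert-butyl N-[(2S)-1-(3,5-dimethoxyphenyl)propan-2-yl]carbamate | COc1cc(C[C@H](C)NC(=O)OC(C)(C)C)cc(OC)c1 | intermediate
8 | (2S)-1-(3,5-dimethoxyphenyl)propan-2-amine | COc1cc(C[C@H](C)N)cc(OC)c1 | intermediate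
9 | (2S)-N,N-dibenzyl-1-(3,5-dimethoxyphenyl)propan-2-amine | COc1cc(C[C@H](C)N(Cc2ccccc2)Cc2ccccc2)cc(OC)c1 | intermediate
10 | {4-[(2S)-2-(dibenzylamino)propyl]-2,6-dimethoxyphenyl}lithium | [Li]c1c(OC)cc(C[C@H](C)N(Cc2ccccc2)Cc2ccccc2)cc1OC | intermediate
11 | 4-[(2S)-2-(dibenzylamino)propyl]-2,6-dimethoxybenzaldehyde | O=Cc1c(OC)cc(C[C@H](C)N(Cc2ccccc2)Cc2ccccc2)cc1OC | intermediate
12 | 1-{4-[(2S)-2-(dibenzylamino)propyl]-2,6-dimethoxyphenyl}prop-2-en-1-ol (both carbinol epimers) | C=CC(O)c1c(OC)cc(C[C@H](C)N(Cc2ccccc2)Cc2ccccc2)cc1OC | intermediate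
13 | 3,5-dimethoxytoluene | COc1cc(C)cc(OC)c1 | starting material
14 | (2,6-dimethoxy-4-methylphenyl)lithium | [Li]c1c(OC)cc(C)cc1OC | intermediate
15 | 2,6-dimethoxy-4-methylbenzaldehyde | COc1cc(C)cc(OC)c1C=O | intermediate
16 | 2-hydroxy-6-methoxy-4-methylbenzaldehyde | COc1cc(C)cc(O)c1C=O | intermediate
17 | 2-formyl-3-methoxy-5-methylphenyl trifluoromethanesulfonate | COc1cc(C)cc(OS(=O)(=O)C(F)(F)F)c1C=O | intermediate
18 | 2-ethenyl-6-methoxy-4-methylbenzaldehyde | C=Cc1cc(C)cc(OC)c1C=O | intermediate
19 | [(2E)-3-{4-[(2S)-2-(dibenzylamino)propyl]-2,6-dimethoxyphenyl}prop-2-en-1-yl](ethyl)zinc | CC[Zn]C/C=C/c1c(OC)cc(C[C@H](C)N(Cc2ccccc2)Cc2ccccc2)cc1OC | intermediate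
20 | 2-{4-[(2S)-2-(dibenzylamino)propyl]-2,6-dimethoxyphenyl}-1-(2-ethenyl-6-methoxy-4-methylphenyl)but-3-en-1-ol (diastereomer mixture at C1/C2) | C=Cc1cc(C)cc(OC)c1C(O)C(C=C)c1c(OC)cc(C[C@H](C)N(Cc2ccccc2)Cc2ccccc2)cc1OC | intermediate
21 | 2-{4-[(2S)-2-(dibenzylamino)propyl]-2,6-dimethoxyphenyl}-8-methoxy-6-methyl-1,2-dihydronaphthalen-1-ol (diastereomer mixture at C1/C2) | COc1cc(C)cc2c1C(O)C(c1c(OC)cc(C[C@H](C)N(Cc3ccccc3)Cc3ccccc3)cc1OC)C=C2 | intermediate
22 | 2-{4-[(2S)-2-(dibenzylamino)propyl]-2,6-dimethoxyphenyl}-8-methoxy-6-methylnaphthalen-1(2H)-one | COc1cc(C)cc2c1C(=O)C(c1c(OC)cc(C[C@H](C)N(Cc3ccccc3)Cc3ccccc3)cc1OC)C=C2 | intermediate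
23 | 2-{4-[(2S)-2-(dibenzylamino)propyl]-2,6-dimethoxyphenyl}-8-methoxy-6-methylnaphthalen-1-ol | COc1cc(C[C@H](C)N(Cc2ccccc2)Cc2ccccc2)cc(OC)c1-c1ccc2cc(C)cc(OC)c2c1O | intermediate
24 | 2-{4-[(2S)-2-aminopropyl]-2,6-dimethoxyphenyl}-8-methoxy-6-methylnaphthalen-1-ol | COc1cc(C[C@H](C)N)cc(OC)c1-c1ccc2cc(C)cc(OC)c2c1O | intermediate
25 | 2-{4-[(2S)-2-acetamidopropyl]-2,6-dimethoxyphenyl}-8-methoxy-6-methylnaphthalen-1-yl acetate | COc1cc(C[C@H](C)NC(C)=O)cc(OC)c1-c1ccc2cc(C)cc(OC)c2c1OC(C)=O | intermediate
26 | 2-[(3S)-6,8-dimethoxy-1,3-dimethyl-3,4-dihydroisoquinolin-7-yl]-8-methoxy-6-methylnaphthalen-1-yl acetate | COc1cc2c(c(OC)c1-c1ccc3cc(C)cc(OC)c3c1OC(C)=O)C(C)=N[C@@H](C)C2 | intermediate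
27 | 2-[(3S)-6,8-dimethoxy-1,3-dimethyl-3,4-dihydroisoquinolin-7-yl]-8-methoxy-6-methylnaphthalen-1-ol | COc1cc2c(c(OC)c1-c1ccc3cc(C)cc(OC)c3c1O)C(C)=N[C@@H](C)C2 | target

**Step count**

Total: 17 steps. Longest linear sequence: 13 steps (steps 1–6, then 11–17); the aldehyde branch (steps 7–10) joins at step 11.

**Steps most likely to fail, with fallbacks**

Step 11. The congested allylzinc may add slowly or reversibly to the di-ortho-substituted aldehyde, so that retro-allylation drains material to the linear adduct, or ethyl transfer or reduction of the aldehyde competes. The fallback replaces the in-situ allylzinc by an isolable allylboron reagent. It sets out from 12, which is acetylated (Ac2O, Et3N, DMAP, CH2Cl2) to 1-{4-[(2S)-2-(dibenzylamino)propyl]-2,6-dimethoxyphenyl}prop-2-en-1-yl acetate F1. Palladium-catalysed Miyaura borylation of this allylic acetate (B2pin2, Pd2(dba)3, DMSO, 50 °C) should give the linear (E)-3-arylallyl pinacol boronate F2. Uncatalysed allylboration of 18 with F2 (toluene, rt → 60 °C) is irreversible and proceeds through a closed chair transition state to the pinacol borate ester of the branched alcohol F3. Hydrolytic work-up of F3 (triethanolamine or aq. NaHCO3) returns to the route at 20.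

Step 12. The benzylic carbinol may lose water during or after ring closure, which would aromatise the ring to a naphthalene lacking the C5' oxygen; the free hydroxyl may also promote ruthenium hydride alkene migration or hold the catalyst. The fallback masks the hydroxyl before metathesis. It sets out from 20, which is silylated (TMSCl, imidazole, DMF) to the trimethylsilyl ether of the dienol F4. Ring-closing metathesis of F4 under the same catalyst should give the trimethylsilyl ether of the dihydronaphthalenol F5. Buffered desilylation of F5 (TBAF, AcOH, THF, 0 °C) returns to the route at 21.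

Step 13. The electron-rich naphthol is formed in the presence of the periodinane and may be oxidised further to quinone-type products or coupled oxidatively; the amine may also be oxidised. The fallback moves the oxidation ahead of ring closure, so that the oxidant never meets a phenol. It sets out from 20, which is oxidised (Dess–Martin periodinane, NaHCO3, CH2Cl2, 0 °C, base-free work-up to avoid alkene migration into conjugation) to 2-{4-[(2S)-2-(dibenzylamino)propyl]-2,6-dimethoxyphenyl}-1-(2-ethenyl-6-methoxy-4-methylphenyl)but-3-en-1-one F6. Ring-closing metathesis of F6 (second-generation Grubbs catalyst, CH2Cl2, 40 °C) should give ketone 22, which tautomerises in the flask, and the sequence returns to the route at 23.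

**Further compounds**

F1 | step 11 | 1-{4-[(2S)-2-(dibenzylamino)propyl]-2,6-dimethoxyphenyl}prop-2-en-1-yl acetate | C=CC(OC(C)=O)c1c(OC)cc(C[C@H](C)N(Cc2ccccc2)Cc2ccccc2)cc1OC
F2 | step 11 | (2S)-N,N-dibenzyl-1-{3,5-dimethoxy-4-[(1E)-3-(4,4,5,5-tetramethyl-1,3,2-dioxaborolan-2-yl)prop-1-en-1-yl]phenyl}propan-2-amine | CC1(C)OB(C/C=C/c2c(OC)cc(C[C@H](C)N(Cc3ccccc3)Cc3ccccc3)cc2OC)OC1(C)C
F3 | step 11 | pinacol borate ester of dienol 20 | C=Cc1cc(C)cc(OC)c1C(OB1OC(C)(C)C(C)(C)O1)C(C=C)c1c(OC)cc(C[C@H](C)N(Cc2ccccc2)Cc2ccccc2)cc1OC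
F4 | step 12 | trimethylsilyl ether of dienol 20 | C=Cc1cc(C)cc(OC)c1C(O[Si](C)(C)C)C(C=C)c1c(OC)cc(C[C@H](C)N(Cc2ccccc2)Cc2ccccc2)cc1OC
F5 | step 12 | trimethylsilyl ether of dihydronaphthalenol 21 | COc1cc(C)cc2c1C(O[Si](C)(C)C)C(c1c(OC)cc(C[C@H](C)N(Cc3ccccc3)Cc3ccccc3)cc1OC)C=C2
F6 | step 13 | 2-{4-[(2S)-2-(dibenzylamino)propyl]-2,6-dimethoxyphenyl}-1-(2-ethenyl-6-methoxy-4-methylphenyl)but-3-en-1-one | C=Cc1cc(C)cc(OC)c1C(=O)C(C=C)c1c(OC)cc(C[C@H](C)N(Cc2ccccc2)Cc2ccccc2)cc1OC
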